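## Retrosynthetic overview

1. The target comes from a catechol spiro-ketone by Ag2O oxidation and ortho-quinone to quinone-methide tautomerisation; the catechol comes from a spiro dienone by hydrogenation and BBr3 deprotection.
2. Key step, last ring formed: Pd/CO carbonylative Heck cyclisation of a C7 enol triflate onto a C14 bicyclo[3.1.0]hexenyl group. CO becomes the ketone carbon, both C–C bonds of the cyclopentenone form at once, and the spiro centre is set by addition anti to the cyclopropane.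
3. The C14–C2' bond is made by one-pot borylation/Suzuki coupling of a bicyclo[3.1.0]hexenyl triflate with a 14-bromo-7-oxoabietane; rings A, B and C come intact from (+)-carnosic acid.
4. The bicyclo[3.1.0]hexane (five- and three-membered rings formed together) comes from a lithium-amide-induced intramolecular cyclopropanation of an unsaturated terminal epoxide, whose carbinol carbon is a traceless stereocontrol element.
5. The epoxide comes from E-selective cross-metathesis of (R)-1,2-epoxy-5-hexene with an alkene whose isopropyl stereocentre is set by an organocatalytic Michael addition.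

Assumption (one line): (+)-carnosic acid and (R)-1,2-epoxy-5-hexene are taken as commercial; abietane locants C1–C20 are used for the diterpene half, primed bicyclo[3.1.0]hexane locants for the other half (C2' = spiro carbon, C6' = cyclopropane carbon carrying the side chain), and "ketal side chain" means (3S)-4-methyl-1-(2-methyl-1,3-dioxolan-2-yl)pentan-3-yl.

## Route

Step 1
Reactants: 1 3-methylbutanal; 2 but-3-en-2-one
Product: 3 (2S)-5-oxo-2-(propan-2-yl)hexanal
Conditions: (S)-2-[methoxy(diphenyl)methyl]pyrrolidine (5 mol %), ethyl 3,4-dihydroxybenzoate (20 mol %), neat, 4 °C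
Reagents that add atoms: none
Why: Enamine-catalysed asymmetric Michael addition in which the CPh2(OMe) group of the (S)-prolinol ether shields one face of the E-enamine of 1 so that 2 adds from the open face and sets the 2S centre.

Step 2
Reactants: 3 (2S)-5-oxo-2-(propan-2-yl)hexanal
Product: 4 (5S)-5-(propan-2-yl)hept-6-en-2-one
Conditions: Ph3PCH3Br, KN(SiMe3)2, THF, −78 → 0 °C
Reagents that add atoms: methyltriphenylphosphonium bromide, C[P+](c1ccccc1)(c1ccccc1)c1ccccc1.[Br-]
Why: Wittig methylenation with a non-stabilised ylide at low temperature is selective for the aldehyde over the methyl ketone and leaves the α-stereocentre untouched.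

Step 3
Reactants: 4 (5S)-5-(propan-2-yl)hept-6-en-2-one
Product: 5 2-methyl-2-[(3S)-3-(propan-2-yl)pent-4-en-1-yl]-1,3-dioxolane
Conditions: HOCH2CH2OH, PPTS (cat.), benzene, reflux, Dean–Stark
Reagents that add atoms: ethane-1,2-diol, OCCO
Why: Acid-catalysed ketalisation with azeotropic water removal masks the methyl ketone against the strong bases used later and involves no stereocentre.

Step 4
Reactants: 5 2-methyl-2-[(3S)-3-(propan-2-yl)pent-4-en-1-yl]-1,3-dioxolane; 6 (2R)-2-(but-3-en-1-yl)oxirane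
Product: 7 (2R)-2-[(3E,5S)-7-(2-methyl-1,3-dioxolan-2-yl)-5-(propan-2-yl)hept-3-en-1-yl]oxirane
Conditions: second-generation Grubbs catalyst RuCl2(=CHPh)(PCy3)(H2IMes) (5 mol %), 6 (3 equiv), CH2Cl2, 40 °C
Reagents that add atoms: none
Why: Olefin cross-metathesis between the unhindered alkene of 6 used in excess and the allylically branched alkene 5 gives the thermodynamically favoured E-alkene while both existing stereocentres stay untouched.

Step 5
Reactants: 7 (2R)-2-[(3E,5S)-7-(2-methyl-1,3-dioxolan-2-yl)-5-(propan-2-yl)hept-3-en-1-yl]oxirane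
Product: 8 (1S,2R,5S,6S)-6-[(3S)-4-methyl-1-(2-methyl-1,3-dioxolan-2-yl)pentan-3-yl]bicyclo[3.1.0]hexan-2-ol
Conditions: lithium 2,2,6,6-tetramethylpiperidide (from n-BuLi and 2,2,6,6-tetramethylpiperidine, 2.5 equiv), t-BuOMe, 0 °C → rt; H2O
Reagents that add atoms: none
Why: Hodgson-type intramolecular cyclopropanation of an unsaturated terminal epoxide in which the amide base lithiates the epoxide CH2 trans to the chain and this carbon adds across the tethered E-alkene with inversion, so that the epoxide stereocentre fixes C1 and C5 (hydroxyl trans to the cyclopropane) and the E geometry places the side chain exo at C6.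

Step 6
Reactants: 8 (1S,2R,5S,6S)-6-[(3S)-4-methyl-1-(2-methyl-1,3-dioxolan-2-yl)pentan-3-yl]bicyclo[3.1.0]hexan-2-ol
Product: 9 (1S,5S,6S)-6-[(3S)-4-methyl-1-(2-methyl-1,3-dioxolan-2-yl)pentan-3-yl]bicyclo[3.1.0]hexan-2-one
Conditions: n-Pr4N[RuO4] (5 mol %), N-methylmorpholine N-oxide, 4 Å MS, CH2Cl2, rt
Reagents that add atoms: none
Why: Ley–Griffith oxidation of the secondary alcohol gives the cyclopropyl ketone and erases the carbinol centre that served as a traceless control element.

Step 7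
Reactants: 9 (1S,5S,6S)-6-[(3S)-4-methyl-1-(2-methyl-1,3-dioxolan-2-yl)pentan-3-yl]bicyclo[3.1.0]hexan-2-one
Product: 11 (1S,5S,6S)-6-(ketal side chain)bicyclo[3.1.0]hex-2-en-2-yl trifluoromethanesulfonate, via potassium enolate 10 (not isolated)
Conditions: KN(SiMe3)2, THF, −78 °C; then PhNTf2, −78 → 0 °C
Reagents that add atoms: N-phenylbis(trifluoromethanesulfonimide), O=S(=O)(N(c1ccccc1)S(=O)(=O)C(F)(F)F)C(F)(F)F
Why: Enolisation can only occur toward C3 because C1 is a cyclopropane bridgehead, and O-triflation of the enolate gives the enol triflate without touching a stereocentre.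

Step 8
Reactants: 12 (+)-carnosic acid [(5S,10R)-11,12-dihydroxyabieta-8,11,13-trien-20-oic acid]
Product: 13 methyl (5S,10R)-11,12-dimethoxyabieta-8,11,13-trien-20-oate
Conditions: MeI (excess), K2CO3, DMF, 50 °C, argon
Reagents that add atoms: iodomethane, CI
Why: Exhaustive Williamson-type O-methylation of the carboxylic acid and both phenols protects the catechol as robust methyl ethers and leaves C5 and C10 unchanged.

Step 9
Reactants: 13 methyl (5S,10R)-11,12-dimethoxyabieta-8,11,13-trien-20-oate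
Product: 14 (5S,10R)-11,12-dimethoxyabieta-8,11,13-trien-20-ol
Conditions: LiAlH4, THF, reflux; H2O
Reagents that add atoms: none
Why: Hydride reduction of the hindered angular ester with LiAlH4 gives the neopentyl primary alcohol.

Step 10
Reactants: 14 (5S,10R)-11,12-dimethoxyabieta-8,11,13-trien-20-ol
Product: 15 (5S,10R)-11,12-dimethoxyabieta-8,11,13-trien-20-al
Conditions: n-Pr4N[RuO4] (5 mol %), N-methylmorpholine N-oxide, 4 Å MS, CH2Cl2, rt
Reagents that add atoms: none
Why: Ley–Griffith oxidation stops cleanly at the non-enolisable angular aldehyde.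

Step 11
Reactants: 15 (5S,10R)-11,12-dimethoxyabieta-8,11,13-trien-20-al
Product: 17 (5S,10S)-11,12-dimethoxyabieta-8,11,13-triene, via hydrazone 16 (not isolated)
Conditions: N2H4·H2O, KOH, diethylene glycol, 130 → 200 °C
Reagents that add atoms: none
Why: Wolff–Kishner reduction in its Huang-Minlon form converts the angular aldehyde through its hydrazone into the C20 methyl group of the abietane skeleton.

Step 12
Reactants: 17 (5S,10S)-11,12-dimethoxyabieta-8,11,13-triene
Product: 18 (5S,10S)-14-bromo-11,12-dimethoxyabieta-8,11,13-triene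
Conditions: NBS, MeCN, 0 °C → rt, dark
Reagents that add atoms: N-bromosuccinimide, O=C1CCC(=O)N1Br
Why: Electrophilic aromatic bromination occurs at C14, which is the only free ring position and lies para to the 11-methoxy group.

Step 13
Reactants: 18 (5S,10S)-14-bromo-11,12-dimethoxyabieta-8,11,13-triene
Product: 19 (5S,10S)-14-bromo-11,12-dimethoxyabieta-8,11,13-trien-7-one
Conditions: CrO3, AcOH–Ac2O, 0 °C → rt
Reagents that add atoms: chromium trioxide, O=[Cr](=O)=O
Why: Benzylic oxidation with chromium trioxide takes place at the secondary benzylic C7, which is activated through the para 12-methoxy group, and gives the aryl ketone.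

Step 14
Reactants: 11 (1S,5S,6S)-6-(ketal side chain)bicyclo[3.1.0]hex-2-en-2-yl trifluoromethanesulfonate; 19 (5S,10S)-14-bromo-11,12-dimethoxyabieta-8,11,13-trien-7-one
Product: 21 (5S,10S)-11,12-dimethoxy-14-[(1'S,5'S,6'S)-6'-(ketal side chain)bicyclo[3.1.0]hex-2'-en-2'-yl]abieta-8,11,13-trien-7-one, via alkenyl boronate 20 (not isolated)
Conditions: B2pin2, PdCl2(PPh3)2 (3 mol %), PPh3, KOPh, toluene, 50 °C; then 19, Pd(OAc)2 (5 mol %), SPhos (10 mol %), aq. K3PO4, 90 °C
Reagents that add atoms: none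
Why: One-pot Miyaura borylation of the alkenyl triflate followed by Suzuki–Miyaura coupling with the di-ortho-substituted aryl bromide under a bulky biarylphosphine joins the two fragments at C14–C2' without touching any stereocentre.

Step 15
Reactants: 21 (5S,10S)-11,12-dimethoxy-14-[(1'S,5'S,6'S)-6'-(ketal side chain)bicyclo[3.1.0]hex-2'-en-2'-yl]abieta-8,11,13-trien-7-one
Product: 23 (5S,10S)-11,12-dimethoxy-14-[(1'S,5'S,6'S)-6'-(ketal side chain)bicyclo[3.1.0]hex-2'-en-2'-yl]abieta-6,8,11,13-tetraen-7-yl trifluoromethanesulfonate, via potassium enolate 22 (not isolated)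
Conditions: KN(SiMe3)2, THF, −78 °C; then PhNTf2, −78 → 0 °C
Reagents that add atoms: N-phenylbis(trifluoromethanesulfonimide), O=S(=O)(N(c1ccccc1)S(=O)(=O)C(F)(F)F)C(F)(F)F
Why: Deprotonation at C6, the only α-position of the aryl ketone, and O-triflation give the conjugated enol triflate.

Step 16
Reactants: 23 (5S,10S)-11,12-dimethoxy-14-[(1'S,5'S,6'S)-6'-(ketal side chain)bicyclo[3.1.0]hex-2'-en-2'-yl]abieta-6,8,11,13-tetraen-7-yl trifluoromethanesulfonate
Product: 24 spiro dienone in which the new C=O joins abietane C7 and spiro carbon C2' (2'R; C14 on the cyclopropane face); 11,12-dimethoxyabieta-6,8,11,13-tetraene; bicyclo[3.1.0]hex-3'-ene; ketal side chain exo on C6'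
Conditions: Pd(PPh3)4 (10 mol %), CO (20 bar), Et3N, MeCN–toluene, 90 °C
Reagents that add atoms: carbon monoxide, [C-]#[O+]
Why: Carbonylative Heck reaction (cyclic acylpalladation) in which oxidative addition of zerovalent palladium into the C7–OTf bond and CO insertion are followed by 5-exo syn-acylpalladation of the twisted C2'=C3' alkene from the face anti to the cyclopropane, which sets the spiro centre with C14 syn to the cyclopropane, and syn β-hydride elimination toward C4' then releases the dienone.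

Step 17
Reactants: 24 spiro dienone
Product: 25 spiro ketone: as 24 but with C6–C7 and C3'–C4' saturated (C7 epimers)
Conditions: H2 (10 bar), [Ir(cod)(PCy3)(py)]PF6 (5 mol %), CH2Cl2, rt
Reagents that add atoms: none
Why: Homogeneous iridium-catalysed hydrogenation saturates the enone C6=C7 bond and the cyclopentene without opening the cyclopropane, and the new C7 centre is uncontrolled but irrelevant because it becomes sp2 again in the last step.

Step 18
Reactants: 25 spiro ketone (C7 epimers)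
Product: 26 catechol diketone: as 25 with 11,12-dihydroxy groups and the free (3S)-2-methyl-6-oxoheptan-3-yl side chain on C6'
Conditions: BBr3, CH2Cl2, −78 → 0 °C; then H2O
Reagents that add atoms: water, O
Why: Lewis-acid ether cleavage with BBr3 demethylates both aryl methyl ethers and opens the dioxolane, so that aqueous work-up delivers the catechol and the methyl ketone.

Step 19
Reactants: 26 catechol diketone
Product: 28 target CNP0140364.1, via ortho-quinone 27 (not isolated)
Conditions: Ag2O, Et2O, rt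
Reagents that add atoms: none
Why: Two-electron oxidation of the catechol by Ag2O gives the 11,12-ortho-quinone, which tautomerises through the acidic C7–H to the conjugated 11-hydroxy quinone methide of the target with all stereocentres unchanged.

## Compound list

1 | 3-methylbutanal | CC(C)CC=O | starting material
2 | but-3-en-2-one | CC(=O)C=C | starting material
3 | (2S)-5-oxo-2-(propan-2-yl)hexanal | CC(=O)CC[C@@H](C(C)C)C=O | intermediate
4 | (5S)-5-(propan-2-yl)hept-6-en-2-one | CC(=O)CC[C@@H](C(C)C)C=C | intermediate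
5 | 2-methyl-2-[(3S)-3-(propan-2-yl)pent-4-en-1-yl]-1,3-dioxolane | CC1(CC[C@@H](C(C)C)C=C)OCCO1 | intermediate
6 | (2R)-2-(but-3-en-1-yl)oxirane | C=CCC[C@@H]1CO1 | starting material
7 | (2R)-2-[(3E,5S)-7-(2-methyl-1,3-dioxolan-2-yl)-5-(propan-2-yl)hept-3-en-1-yl]oxirane | CC1(CC[C@@H](C(C)C)/C=C/CC[C@@H]2CO2)OCCO1 | intermediate
8 | (1S,2R,5S,6S)-6-[(3S)-4-methyl-1-(2-methyl-1,3-dioxolan-2-yl)pentan-3-yl]bicyclo[3.1.0]hexan-2-ol; OH trans to the cyclopropane; side chain exo | CC1(CC[C@@H](C(C)C)[C@H]2[C@@H]3CC[C@@H](O)[C@@H]32)OCCO1 | intermediate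
9 | (1S,5S,6S)-6-[(3S)-4-methyl-1-(2-methyl-1,3-dioxolan-2-yl)pentan-3-yl]bicyclo[3.1.0]hexan-2-one | CC1(CC[C@@H](C(C)C)[C@H]2[C@@H]3CCC(=O)[C@@H]32)OCCO1 | intermediate
10 | potassium enolate of 9 (C2=C3; not isolated) | CC1(CC[C@@H](C(C)C)[C@H]2[C@@H]3CC=C([O-])[C@@H]32)OCCO1.[K+] | intermediate
11 | (1S,5S,6S)-6-(ketal side chain)bicyclo[3.1.0]hex-2-en-2-yl trifluoromethanesulfonate | CC1(CC[C@@H](C(C)C)[C@H]2[C@@H]3CC=C(OS(=O)(=O)C(F)(F)F)[C@@H]32)OCCO1 | intermediate
12 | (+)-carnosic acid, (5S,10R)-11,12-dihydroxyabieta-8,11,13-trien-20-oic acid | CC(C)c1cc2c(c(O)c1O)[C@@]1(C(=O)O)CCCC(C)(C)[C@@H]1CC2 | starting material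
13 | methyl (5S,10R)-11,12-dimethoxyabieta-8,11,13-trien-20-oate | CC(C)c1cc2c(c(OC)c1OC)[C@@]1(C(=O)OC)CCCC(C)(C)[C@@H]1CC2 | intermediate
14 | (5S,10R)-11,12-dimethoxyabieta-8,11,13-trien-20-ol | CC(C)c1cc2c(c(OC)c1OC)[C@@]1(CO)CCCC(C)(C)[C@@H]1CC2 | intermediate
15 | (5S,10R)-11,12-dimethoxyabieta-8,11,13-trien-20-al | CC(C)c1cc2c(c(OC)c1OC)[C@@]1(C=O)CCCC(C)(C)[C@@H]1CC2 | intermediate
16 | hydrazone of 15 (not isolated) | CC(C)c1cc2c(c(OC)c1OC)[C@@]1(C=NN)CCCC(C)(C)[C@@H]1CC2 | intermediate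
17 | (5S,10S)-11,12-dimethoxyabieta-8,11,13-triene | CC(C)c1cc2c(c(OC)c1OC)[C@@]1(C)CCCC(C)(C)[C@@H]1CC2 | intermediate
18 | (5S,10S)-14-bromo-11,12-dimethoxyabieta-8,11,13-triene | CC(C)c1c(Br)c2c(c(OC)c1OC)[C@@]1(C)CCCC(C)(C)[C@@H]1CC2 | intermediate
19 | (5S,10S)-14-bromo-11,12-dimethoxyabieta-8,11,13-trien-7-one | CC(C)c1c(Br)c2c(c(OC)c1OC)[C@@]1(C)CCCC(C)(C)[C@@H]1CC2=O | intermediate
20 | 2-[(1S,5S,6S)-6-(ketal side chain)bicyclo[3.1.0]hex-2-en-2-yl]-4,4,5,5-tetramethyl-1,3,2-dioxaborolane (not isolated) | CC1(CC[C@@H](C(C)C)[C@H]2[C@@H]3CC=C(B4OC(C)(C)C(C)(C)O4)[C@@H]32)OCCO1 | intermediate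
21 | (5S,10S)-11,12-dimethoxy-14-[(1'S,5'S,6'S)-6'-(ketal side chain)bicyclo[3.1.0]hex-2'-en-2'-yl]abieta-8,11,13-trien-7-one | CC1(CC[C@@H](C(C)C)[C@H]2[C@@H]3CC=C(c4c(C(C)C)c(OC)c(OC)c5[C@@]6(C)CCCC(C)(C)[C@@H]6CC(=O)c45)[C@@H]32)OCCO1 | intermediate
22 | potassium enolate of 21 (C6=C7; not isolated) | CC1(CC[C@@H](C(C)C)[C@H]2[C@@H]3CC=C(c4c(C(C)C)c(OC)c(OC)c5[C@@]6(C)CCCC(C)(C)[C@@H]6C=C([O-])c45)[C@@H]32)OCCO1.[K+] | intermediate
23 | (5S,10S)-11,12-dimethoxy-14-[(1'S,5'S,6'S)-6'-(ketal side chain)bicyclo[3.1.0]hex-2'-en-2'-yl]abieta-6,8,11,13-tetraen-7-yl trifluoromethanesulfonate | CC1(CC[C@@H](C(C)C)[C@H]2[C@@H]3CC=C(c4c(C(C)C)c(OC)c(OC)c5[C@@]6(C)CCCC(C)(C)[C@@H]6C=C(OS(=O)(=O)C(F)(F)F)c45)[C@@H]32)OCCO1 | intermediate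
24 | spiro dienone: C=O between abietane C7 and spiro C2' (2'R; C14 syn to the cyclopropane); 11,12-dimethoxy; C6=C7 and C3'=C4' double bonds; ketal side chain exo on C6' | CC1(CC[C@@H](C(C)C)[C@H]2[C@@H]3C=C[C@@]4(C(=O)C=5c6c4c(C(C)C)c(OC)c(OC)c6[C@@]7(C)CCCC(C)(C)[C@@H]7C=5)[C@@H]32)OCCO1 | intermediate
25 | spiro ketone: 24 with C6–C7 and C3'–C4' saturated (C7 epimers) | CC1(CC[C@@H](C(C)C)[C@H]2[C@@H]3CC[C@@]4(C(=O)C5c6c4c(C(C)C)c(OC)c(OC)c6[C@@]7(C)CCCC(C)(C)[C@@H]7C5)[C@@H]32)OCCO1 | intermediate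
26 | catechol diketone: 25 with 11,12-dihydroxy groups and the (3S)-2-methyl-6-oxoheptan-3-yl side chain | CC(=O)CC[C@@H](C(C)C)[C@H]1[C@@H]2CC[C@@]3(C(=O)C4c5c3c(C(C)C)c(O)c(O)c5[C@@]6(C)CCCC(C)(C)[C@@H]6C4)[C@@H]21 | intermediate
27 | ortho-quinone: 11,12-dioxoabieta-8,13-diene form of 26 (not isolated) | CC(=O)CC[C@@H](C(C)C)[C@H]1[C@@H]2CC[C@@]3(C(=O)C4C=5C3=C(C(C)C)C(=O)C(=O)C=5[C@@]6(C)CCCC(C)(C)[C@@H]6C4)[C@@H]21 | intermediate
28 | CNP0140364.1: (5S,10S)-11-hydroxy-12-oxoabieta-7,9(11),13-triene with C7 and C14 bridged by C(=O)–C2' of (1'S,2'R,5'S,6'S)-6'-[(3S)-2-methyl-6-oxoheptan-3-yl]bicyclo[3.1.0]hexane | CC(=O)CC[C@@H](C(C)C)[C@H]1[C@@H]2CC[C@@]3(C(=O)C4=C5C3=C(C(C)C)C(=O)C(O)=C5[C@@]3(C)CCCC(C)(C)[C@@H]3C4)[C@@H]21 | target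

## Step count and risk

Total step count: 19.
Longest linear sequence: 13 steps (steps 1–7, then 14–19); the carnosic acid branch is 12 steps (8–13, then 14–19).

The three steps most likely to fail:

Step 16 (carbonylative Heck spirocyclisation). Insertion into the hindered trisubstituted alkene may be slow, and palladium hydride could re-add and open the cyclopropane. The fallback sets out from enol triflate 23 and comes back at spiro dienone 24, using a dipolar cycloaddition instead of a migratory insertion. Reductive carbonylation (Pd(OAc)2, dppp, CO 1 bar, Et3SiH, Et3N, DMF) gives enal F1, and NH2OH·HCl in pyridine gives aldoxime F2. Aqueous NaOCl in CH2Cl2 oxidises F2 in the flask to nitrile oxide F3, which undergoes intramolecular nitrile oxide–alkene cycloaddition anti to the cyclopropane to give isoxazoline F4. Mo(CO)6 in wet MeCN cleaves the N–O bond to β-hydroxy ketone F5, and the Burgess reagent dehydrates F5 toward C4' to give 24.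

Step 14 (coupling at the doubly ortho-substituted C14). The fallback sets out from bromo ketone 19 together with ketone 9 and comes back at 21, using carbonyl addition and dehydration instead of cross-coupling. LiN(SiMe3)2 and then t-BuLi convert 19 in the flask into C14-lithiated lithium enolate F6. After transmetalation with CeCl3 this adds to the carbonyl group of 9 to give tertiary carbinol F7. The Burgess reagent then eliminates water toward C3', which carries the only β-hydrogens, to give 21.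

Step 18 (BBr3 global deprotection in the presence of two ketones and the cyclopropane). The fallback sets out from 25 and comes back at ortho-quinone 27. Dilute HCl in THF removes the dioxolane to give dimethoxy diketone F8, and (NH4)2Ce(NO3)6 in aqueous MeCN then effects oxidative demethylation directly to 27, which tautomerises to 28 as in step 19.

## Further compounds

F1 | step 16 | (5S,10S)-11,12-dimethoxy-14-[(1'S,5'S,6'S)-6'-(ketal side chain)bicyclo[3.1.0]hex-2'-en-2'-yl]abieta-6,8,11,13-tetraene-7-carbaldehyde | CC1(CC[C@@H](C(C)C)[C@H]2[C@@H]3CC=C(c4c(C(C)C)c(OC)c(OC)c5[C@@]6(C)CCCC(C)(C)[C@@H]6C=C(C=O)c45)[C@@H]32)OCCO1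
F2 | step 16 | aldoxime of F1 | CC1(CC[C@@H](C(C)C)[C@H]2[C@@H]3CC=C(c4c(C(C)C)c(OC)c(OC)c5[C@@]6(C)CCCC(C)(C)[C@@H]6C=C(C=NO)c45)[C@@H]32)OCCO1
F3 | step 16 | nitrile oxide from F2 | CC1(CC[C@@H](C(C)C)[C@H]2[C@@H]3CC=C(c4c(C(C)C)c(OC)c(OC)c5[C@@]6(C)CCCC(C)(C)[C@@H]6C=C(C#[N+][O-])c45)[C@@H]32)OCCO1
F4 | step 16 | spiro isoxazoline: C=N carbon on C7 and on spiro C2'; ring oxygen on C3' (both anti to the cyclopropane); C6=C7 retained | CC1(CC[C@@H](C(C)C)[C@H]2[C@@H]3C[C@@H]8[C@@]4(C(=NO8)C=5c6c4c(C(C)C)c(OC)c(OC)c6[C@@]7(C)CCCC(C)(C)[C@@H]7C=5)[C@@H]32)OCCO1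
F5 | step 16 | 3'-hydroxy spiro enone (β-hydroxy ketone from F4) | CC1(CC[C@@H](C(C)C)[C@H]2[C@@H]3C[C@@H](O)[C@@]4(C(=O)C=5c6c4c(C(C)C)c(OC)c(OC)c6[C@@]7(C)CCCC(C)(C)[C@@H]7C=5)[C@@H]32)OCCO1
F6 | step 14 | C14-lithiated lithium enolate of 19 | [Li+].[Li+].CC(C)c1[c-]c2c(c(OC)c1OC)[C@@]1(C)CCCC(C)(C)[C@@H]1C=C2[O-]
F7 | step 14 | tertiary carbinol: 2'-hydroxy-2'-aryl adduct of 9 with the 7-oxoabietane C14 (aryl anti to the cyclopropane) | CC1(CC[C@@H](C(C)C)[C@H]2[C@@H]3CC[C@@](O)(c4c(C(C)C)c(OC)c(OC)c5[C@@]6(C)CCCC(C)(C)[C@@H]6CC(=O)c45)[C@@H]32)OCCO1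
F8 | step 18 | dimethoxy diketone: 25 with the free methyl ketone | CC(=O)CC[C@@H](C(C)C)[C@H]1[C@@H]2CC[C@@]3(C(=O)C4c5c3c(C(C)C)c(OC)c(OC)c5[C@@]6(C)CCCC(C)(C)[C@@H]6C4)[C@@H]21
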